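## Structural features

The target is a 3,4-dihydroisoquinoline (ring A: benzene C4a/C5–C8/C8a; ring B: C1=N2–C3–C4) joined through C7 to C2′ of a naphthalene. Ring C is C1′–C4′/C4a′/C8a′ and ring D is C5′–C8′, with primed locants following the naphthalen-1-ol name. Ring A carries OMe on C6 and C8, ring C a free OH on C1′, and ring D an OMe on C8′ (peri to the OH) and a methyl on C6′. The only stereocentre is C3 (S), which bears a methyl group next to the ketimine nitrogen and has no stereogenic neighbour. The fragile groups are the cyclic ketimine (reducible, acidic C1-methyl, so it must come late) and the electron-rich 1-naphthol with a free para position C4′ (sensitive to oxidants and electrophiles). The real difficulty is the C7–C2′ bond: C7 lies between two methoxy groups, C2′ is ortho to the hydroxyl group, and a second, electronically similar position competes on each ring (C5 on ring A, C4′ on ring C). In addition, exactly one of four oxygens must end as a free OH. The key step exploits the position of C2′ in ring C, between the oxygen-bearing C1′ and the CH carbon C3′: C2′ is the α-carbon of a latent aryl ketone (C1′) and the donor of an aldol condensation onto a latent aldehyde (C3′), and C1′, C8a′, C4a′, C4′ and C3′ together with ring D are the skeleton of an isocoumarin. Ring C can therefore be built around a benzylic carbon that already carries ring A.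

Assumption: the given structure has no axial descriptor, so the C7–C2′ axis (three small ortho oxygen substituents and one hydrogen) is treated as configurationally undefined and C3 is the only stereogenic element to be controlled.

## Logic of the disconnections

**20 back to 18 (through 19).** The C1–C8a bond and the C1=N double bond of ring B are cut (Bischler–Napieralski), and the free OH is traced to an O-acetate. The ketimine is thereby made last, after all organometallic steps. The ring-A precursor in 18 is symmetric about the biaryl bond, so both positions ortho to the side chain are the same and no regiochemical question arises. The forward step demands that the naphthol is masked against POCl3 and that the mask comes off without touching the imine or C3.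

**18 back to 16 (through 17).** No skeletal bond is cut; the carbamate on nitrogen is exchanged for the acetamide that supplies C1 and its methyl group, and the same reagent acetylates O1′. The demand is an acidolysis that does not alkylate the electron-rich naphthol.

**16 back to 12 and 14 (through 15); 14 back to 13.** The bond between ring A (C4a) and C4 is cut, an sp2–sp3 bond far from both methoxy groups. This brings in C3 with its nitrogen and methyl group from the chiral pool in one step and leaves an aryl bromide as the only handle that 12 has to carry. The demand is a cross-coupling that tolerates a carbamate N–H and a free naphthol and does not touch the stereocentre β to the metal.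

**12 back to 9 and 6 (through 10 and 11).** This is the key disconnection. Both ring-C bonds of C2′ are cut, C1′–C2′ and C2′=C3′, so the biaryl bond C7–C2′ is traced to the existing bond between ring A and a benzylic carbon. Ring C, the free hydroxyl group and the hindered biaryl bond all disappear at once, and what remains is a benzylic chloride and an enol lactone. The demand is mono-addition of a benzylic carbanion to the lactone carbonyl, then aldol closure and aromatisation, with an aryl bromide present.

**6 back to 3 (through 4 and 5); 3 back to 1 (through 2).** The C3′–C4′ bond and the lactone C–O bond are cut, giving an ortho-toluate and a one-carbon formyl donor; the ester carbon is then cut from the ring. The ring-D pattern (OMe ortho to the carboxyl carbon, methyl para to it) is thereby fixed by two directed metalations. The demand is lithiation ortho to OMe in the first step and at the methyl group ortho to the ester in the second.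

**9 back to 8 and 7.** Only functional group changes: benzylic chloride from alcohol from aldehyde. The carbon that becomes C2′ is already in place between the two methoxy groups in the starting material.

## Other disconnections considered

**Alternative 1:** Cut the biaryl bond C7–C2′ (the obvious first choice). The forward key step is a Suzuki–Miyaura coupling of the boronic acid A1 with the bromonaphthalene A2 to give the biaryl A3, followed by the same ring-B closure. A1 is a 2,6-dimethoxyarylboronic acid, a class that loses boron readily under basic coupling conditions. The coupling has to join two carbons with three ortho substituents between them. A2 still requires a de novo naphthalene synthesis, plus a bromination that must go ortho rather than para to the oxygen on C1′. The chosen plan makes the naphthalene and the biaryl bond in the same operation and needs no regioselective halogenation.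

**Alternative 2:** Cut the same bond, but form it as in the biosynthesis by oxidative coupling of the naphthol A4 with the dihydroisoquinoline A5 (or its phenolic precursor). Both carbons are nucleophilic, so a one- or two-electron oxidant would have to join them. Nothing in A4 distinguishes C2′ from the normally more reactive para position C4′, and nothing in A5 distinguishes C7 from C5. Four cross-coupled regioisomers and the homodimers of A4 are therefore to be expected on mechanistic grounds. The chosen plan fixes both positions by connectivity.

**Alternative 3:** Cut only C1′–C2′ of ring C. The forward key step is an anionic ring annulation of the ortho-(3-arylallyl)benzamide A6 with a lithium amide, in which the 1,3-diarylallyl anion attacks the amide carbonyl and gives 12. This also avoids a biaryl coupling. However, the nucleophile is a stabilised, delocalised anion whose attacking carbon carries the 2,6-dimethoxyaryl group, and the electrophile is a diethylamide flanked by OMe. A6 itself needs three or four extra steps, including an allylation with an SN2/SN2′ ambiguity. The chosen plan uses a localised sp3 benzylic Grignard reagent on an activated lactone and closes the ring onto an unhindered aldehyde, with fewer steps.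

Key step: step 5

## Steps

Step 1
Reactants: 1 3,5-dimethylanisole
Product: 3 methyl 2-methoxy-4,6-dimethylbenzoate, via aryllithium 2 (not isolated)
Conditions: n-BuLi, TMEDA, Et2O, 0 °C to rt; cannulate into ClCO2Me (3 equiv), THF, −78 °C
Reagents that add atoms: methyl chloroformate, COC(=O)Cl
Why: Directed ortho metalation: the methoxy group directs lithiation to the only kind of ortho C–H (C2 and C6 are equivalent); inverse quench into excess chloroformate should give the ester, whose two ortho substituents block a second addition.

Step 2
Reactants: 3 methyl 2-methoxy-4,6-dimethylbenzoate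
Product: 6 isocoumarin 8-methoxy-6-methyl-1H-isochromen-1-one, via benzylic lithium species 4 (not isolated), via aldehyde 5 (not isolated)
Conditions: LiN(i-Pr)2 (1.1 equiv), THF, −78 °C; DMF, −78 to 0 °C; aq. HCl; then TsOH (cat.), toluene, 80 °C
Reagents that add atoms: N,N-dimethylformamide, CN(C)C=O
Why: Lateral lithiation occurs at the methyl group ortho to the ester (chelation by the ester, conjugated anion) and not at the para methyl; formyl transfer from DMF gives the arylacetaldehyde, whose enol closes onto the ester under acid (enol lactonisation with loss of methanol) to the conjugated six-membered enol lactone.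

Step 3
Reactants: 7 4-bromo-2,6-dimethoxybenzaldehyde
Product: 8 (4-bromo-2,6-dimethoxyphenyl)methanol
Conditions: NaBH4, MeOH/THF, 0 °C
Reagents that add atoms: none
Why: Hydride reduction of an aromatic aldehyde; aryl bromide and ethers are inert.

Step 4
Reactants: 8 (4-bromo-2,6-dimethoxyphenyl)methanol
Product: 9 5-bromo-2-(chloromethyl)-1,3-dimethoxybenzene
Conditions: SOCl2, CH2Cl2, 0 °C; evaporate, use at once
Reagents that add atoms: thionyl chloride, O=S(Cl)Cl
Why: Chlorodehydroxylation through the chlorosulfite; the bromine lowers the nucleophilicity of the ring and so limits Friedel–Crafts self-alkylation of this reactive benzylic chloride, which is used without storage.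

Step 5
Reactants: 9 5-bromo-2-(chloromethyl)-1,3-dimethoxybenzene; 6 isocoumarin 8-methoxy-6-methyl-1H-isochromen-1-one
Product: 12 naphthol 2-(4-bromo-2,6-dimethoxyphenyl)-8-methoxy-6-methylnaphthalen-1-ol, via Grignard reagent 10 (not isolated), via keto aldehyde 11 (not isolated)
Conditions: Mg turnings (excess), 2-methyltetrahydrofuran, 0 °C, slow addition of 9; add to 6, THF, −78 to 0 °C; then KOH, MeOH, 0 to 40 °C, argon; dilute aq. HCl
Reagents that add atoms: none
Why: Magnesium should insert into the benzylic C–Cl bond of 9 at 0 °C much faster than into the electron-rich aryl C–Br bond, and both ortho positions of 10 carry OMe, so the reagent can react only through its benzylic carbon. 10 adds to the lactone carbonyl of 6 (C1′, activated by chelation of magnesium between C=O and the neighbouring OMe), and the tetrahedral alkoxide opens by expelling the enolate of the arylacetaldehyde, which after proton transfer is keto aldehyde 11. Base then forms the enolate of the benzyl ketone (its CH2 is acidified by aryl and aroyl), which attacks the aldehyde in a 6-(enolexo)-exo-trig aldol addition; E1cB loss of water and tautomerisation of the 4H-naphthalen-1-one give the naphthol irreversibly. This is the Fujimoto–Belleau reaction (Grignard reagent plus enol lactone, then aldol condensation to a cyclohexenone) applied to a benzo-fused enol lactone, so that the cyclohexenone is the keto form of a 1-naphthol; the conversion of isocoumarins into 1-naphthols by ester enolates and the base-induced recyclisation of 1-alkyl-2-benzopyrylium salts are close relatives. No stereocentre is formed. The step needs mono-addition: the ketone of the ring-opened adduct is flanked by OMe and the side arm and is quickly enolised, so a second addition should be slow when 10 is added to 6 at low temperature. Regiochemistry needs no control, because C1′, C3′ and C4′ are the lactone carbons and C2′ is the Grignard carbon, so the OH is formed at C1′, peri to OMe and ortho to the aryl group, as the only free hydroxyl of the molecule. The only other aldol mode (aldehyde enolate onto the ketone) would give a four-membered ring, and the lactol forms of 11 are reversible, so the material should funnel to 12.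

Step 6
Reactants: 13 tert-butyl N-[(2S)-1-hydroxypropan-2-yl]carbamate (N-Boc-L-alaninol)
Product: 14 tert-butyl N-[(2S)-1-iodopropan-2-yl]carbamate
Conditions: I2, PPh3, imidazole, CH2Cl2, 0 °C to rt
Reagents that add atoms: iodine, II
Why: Appel-type iodination by SN2 displacement at the primary carbon; the stereocentre is not involved and keeps the L-alanine configuration, which is the (S) configuration of C3 in the target.

Step 7
Reactants: 14 tert-butyl N-[(2S)-1-iodopropan-2-yl]carbamate; 12 naphthol 2-(4-bromo-2,6-dimethoxyphenyl)-8-methoxy-6-methylnaphthalen-1-ol
Product: 16 tert-butyl N-[(2S)-1-[4-(1-hydroxy-8-methoxy-6-methylnaphthalen-2-yl)-3,5-dimethoxyphenyl]propan-2-yl]carbamate, via alkylzinc iodide 15 (not isolated)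
Conditions: Zn dust (I2-activated), DMF, rt; then 12, Pd2(dba)3 (2.5 mol %), SPhos (10 mol %), DMF, 40 °C; 15 in excess (3 equiv)
Reagents that add atoms: none
Why: Negishi coupling: zinc inserts into the primary C–I bond, zerovalent palladium with SPhos adds oxidatively to the unhindered aryl bromide (meta to both OMe groups), and reductive elimination outruns β-hydride elimination; the stereocentre is β to zinc and takes no part; Negishi couplings tolerate free phenolic OH, and the excess of 15 covers slow protonolysis.

Step 8
Reactants: 16 tert-butyl N-[(2S)-1-[4-(1-hydroxy-8-methoxy-6-methylnaphthalen-2-yl)-3,5-dimethoxyphenyl]propan-2-yl]carbamate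
Product: 18 diacetate 2-{4-[(2S)-2-acetamidopropyl]-2,6-dimethoxyphenyl}-8-methoxy-6-methylnaphthalen-1-yl acetate, via amine hydrochloride 17 (not isolated)
Conditions: HCl (4 M in dioxane), rt; evaporate; then Ac2O, pyridine, DMAP (cat.), CH2Cl2, rt
Reagents that add atoms: acetic anhydride, CC(=O)OC(C)=O
Why: Acidolysis of the carbamate with chloride as scavenger of the tert-butyl cation, then acyl transfer to both N and O; the N-acetyl group supplies C1 and its methyl group, and the O-acetate masks the naphthol for the next step.

Step 9
Reactants: 18 diacetate 2-{4-[(2S)-2-acetamidopropyl]-2,6-dimethoxyphenyl}-8-methoxy-6-methylnaphthalen-1-yl acetate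
Product: 20 target 2-[(3S)-6,8-dimethoxy-1,3-dimethyl-3,4-dihydroisoquinolin-7-yl]-8-methoxy-6-methylnaphthalen-1-ol, via O-acetyl dihydroisoquinoline 19 (not isolated)
Conditions: POCl3, MeCN, 80 °C; ice, aq. NaHCO3, extraction; crude 19 then K2CO3 (cat.), MeOH, rt
Reagents that add atoms: none
Why: Bischler–Napieralski cyclisation: the nitrilium (or imidoyl phosphate) attacks the position ortho to the side chain, which is para to one OMe and ortho to the other, and both such positions are equivalent; base-catalysed transesterification then removes the aryl acetate without touching the ketimine or C3.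

## Compound list

1 | 3,5-dimethylanisole | COc1cc(C)cc(C)c1 | starting material
2 | (2-methoxy-4,6-dimethylphenyl)lithium | [Li]c1c(C)cc(C)cc1OC | intermediate
3 | methyl 2-methoxy-4,6-dimethylbenzoate | COC(=O)c1c(C)cc(C)cc1OC | intermediate
4 | [3-methoxy-2-(methoxycarbonyl)-5-methylbenzyl]lithium | [Li]Cc1cc(C)cc(OC)c1C(=O)OC | intermediate
5 | methyl 2-methoxy-4-methyl-6-(2-oxoethyl)benzoate | COC(=O)c1c(CC=O)cc(C)cc1OC | intermediate
6 | 8-methoxy-6-methyl-1H-isochromen-1-one | COc1cc(C)cc2C=COC(=O)c12 | intermediate
7 | 4-bromo-2,6-dimethoxybenzaldehyde | COc1cc(Br)cc(OC)c1C=O | starting material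
8 | (4-bromo-2,6-dimethoxyphenyl)methanol | COc1cc(Br)cc(OC)c1CO | intermediate
9 | 5-bromo-2-(chloromethyl)-1,3-dimethoxybenzene | COc1cc(Br)cc(OC)c1CCl | intermediate
10 | (4-bromo-2,6-dimethoxybenzyl)magnesium chloride | COc1cc(Br)cc(OC)c1C[Mg]Cl | intermediate
11 | 2-{2-[(4-bromo-2,6-dimethoxyphenyl)acetyl]-3-methoxy-5-methylphenyl}acetaldehyde | COc1cc(Br)cc(OC)c1CC(=O)c1c(CC=O)cc(C)cc1OC | intermediate
12 | 2-(4-bromo-2,6-dimethoxyphenyl)-8-methoxy-6-methylnaphthalen-1-ol | COc1cc(Br)cc(OC)c1-c1ccc2cc(C)cc(OC)c2c1O | intermediate
13 | tert-butyl N-[(2S)-1-hydroxypropan-2-yl]carbamate | C[C@H](NC(=O)OC(C)(C)C)CO | starting material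
14 | tert-butyl N-[(2S)-1-iodopropan-2-yl]carbamate | C[C@H](NC(=O)OC(C)(C)C)CI | intermediate
15 | {(2S)-2-[(tert-butoxycarbonyl)amino]propyl}zinc iodide | C[C@H](NC(=O)OC(C)(C)C)C[Zn]I | intermediate
16 | tert-butyl N-[(2S)-1-[4-(1-hydroxy-8-methoxy-6-methylnaphthalen-2-yl)-3,5-dimethoxyphenyl]propan-2-yl]carbamate | C[C@H](NC(=O)OC(C)(C)C)Cc1cc(OC)c(-c2ccc3cc(C)cc(OC)c3c2O)c(OC)c1 | intermediate
17 | 2-{4-[(2S)-2-aminopropyl]-2,6-dimethoxyphenyl}-8-methoxy-6-methylnaphthalen-1-ol hydrochloride | C[C@H](N)Cc1cc(OC)c(-c2ccc3cc(C)cc(OC)c3c2O)c(OC)c1.Cl | intermediate
18 | 2-{4-[(2S)-2-acetamidopropyl]-2,6-dimethoxyphenyl}-8-methoxy-6-methylnaphthalen-1-yl acetate | CC(=O)N[C@@H](C)Cc1cc(OC)c(-c2ccc3cc(C)cc(OC)c3c2OC(C)=O)c(OC)c1 | intermediate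
19 | 2-[(3S)-6,8-dimethoxy-1,3-dimethyl-3,4-dihydroisoquinolin-7-yl]-8-methoxy-6-methylnaphthalen-1-yl acetate | COc1cc2c(c(OC)c1-c1ccc3cc(C)cc(OC)c3c1OC(C)=O)C(C)=N[C@@H](C)C2 | intermediate
20 | 2-[(3S)-6,8-dimethoxy-1,3-dimethyl-3,4-dihydroisoquinolin-7-yl]-8-methoxy-6-methylnaphthalen-1-ol | COc1cc2c(c(OC)c1-c1ccc3cc(C)cc(OC)c3c1O)C(C)=N[C@@H](C)C2 | target

## Step count and least certain steps

Total: 9 steps. Longest linear sequence: 6 steps (1, 2, 5, 7, 8, 9 from compound 1, or 3, 4, 5, 7, 8, 9 from compound 7).

**Step 5 (key step).** Three things may go wrong:
- Wurtz homocoupling of the electron-rich benzylic chloride while 10 is formed.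
- A second addition of 10 to the ketone of the ring-opened adduct.
- Air oxidation of the naphtholate during the basic ring closure.

The fallback avoids both the chloride and the Grignard reagent and closes the ring by olefination instead of aldol condensation. It sets out from 8 and 6. Alcohol 8 is heated with triethyl phosphite and ZnI2 in toluene to give diethyl [(4-bromo-2,6-dimethoxyphenyl)methyl]phosphonate F1 (Michaelis–Arbuzov-type phosphonylation of a benzylic alcohol). Its anion (LiN(SiMe3)2, 2 equiv, THF, −78 °C) is acylated by lactone 6 to give the β-ketophosphonate aldehyde F2. This closes C2′=C3′ by an intramolecular Horner–Wadsworth–Emmons reaction on warming, and the resulting 4H-naphthalen-1-one tautomerises, so the route is rejoined at 12.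

**Step 2.** Three things may go wrong:
- Self-condensation of anion 4 with unreacted 3.
- Partial deprotonation at the para methyl group.
- Oligomerisation of the arylacetaldehyde 5 in acid before it lactonises.

The fallback changes the one-carbon electrophile and moves the oxidation-level adjustment to a later point. It sets out from 3. Anion 4 is trapped with formaldehyde (cracked paraformaldehyde) and the alkoxide lactonises to 8-methoxy-6-methyl-3,4-dihydro-1H-isochromen-1-one F3. Grignard reagent 10 opens F3 to the keto alcohol 2-(4-bromo-2,6-dimethoxyphenyl)-1-[2-(2-hydroxyethyl)-6-methoxy-4-methylphenyl]ethan-1-one F4 (in equilibrium with its lactol). Oxidation with 2-iodoxybenzoic acid in DMSO gives 11, where the route is rejoined; base then closes 11 to 12 as in step 5.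

**Step 7.** Three things may go wrong:
- Protonolysis of 15 by the naphthol O–H.
- β-Elimination of the β-amido alkylzinc reagent.
- Slow oxidative addition into the electron-rich aryl bromide.

The fallback changes the order of events so that no acidic O–H is present during the coupling. It sets out from 12, which is acetylated (Ac2O, pyridine, DMAP) to 2-(4-bromo-2,6-dimethoxyphenyl)-8-methoxy-6-methylnaphthalen-1-yl acetate F5. Negishi coupling of F5 with 15 gives the carbamate F6. HCl in dioxane gives the amine hydrochloride F7, and N-acetylation rejoins the route at 18.

**Step 9.** Three things may go wrong: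
- Fragmentation of the nitrilium ion (retro-Ritter loss of the nitrogen side chain).
- Premature loss of the O-acetyl group followed by O-phosphorylation.
- Incomplete cyclisation.

The fallback replaces the amide activation by an iminium cyclisation and an oxidation. It sets out from 17. Pictet–Spengler reaction with acetaldehyde (trifluoroacetic acid, CH2Cl2) gives the tetrahydroisoquinoline F8 as a mixture of C1 epimers, both of which are usable because C1 becomes sp2. N-chlorination (N-chlorosuccinimide, CH2Cl2, −20 °C) gives the N-chloroamine F9. Dehydrochlorination with KOH in ethanol removes the benzylic C1–H and rejoins the route at 20. The nitrogen is the most nucleophilic site, which should spare the naphthol.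

## Further compounds

F1 | step 5 | diethyl [(4-bromo-2,6-dimethoxyphenyl)methyl]phosphonate | CCOP(=O)(OCC)Cc1c(OC)cc(Br)cc1OC
F2 | step 5 | diethyl {1-(4-bromo-2,6-dimethoxyphenyl)-2-[2-methoxy-4-methyl-6-(2-oxoethyl)phenyl]-2-oxoethyl}phosphonate | CCOP(=O)(OCC)C(c1c(OC)cc(Br)cc1OC)C(=O)c1c(CC=O)cc(C)cc1OC
F3 | step 2 | 8-methoxy-6-methyl-3,4-dihydro-1H-isochromen-1-one | COc1cc(C)cc2CCOC(=O)c12
F4 | step 2 | 2-(4-bromo-2,6-dimethoxyphenyl)-1-[2-(2-hydroxyethyl)-6-methoxy-4-methylphenyl]ethan-1-one | COc1cc(Br)cc(OC)c1CC(=O)c1c(CCO)cc(C)cc1OC
F5 | step 7 | 2-(4-bromo-2,6-dimethoxyphenyl)-8-methoxy-6-methylnaphthalen-1-yl acetate | COc1cc(Br)cc(OC)c1-c1ccc2cc(C)cc(OC)c2c1OC(C)=O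
F6 | step 7 | 2-{4-[(2S)-2-[(tert-butoxycarbonyl)amino]propyl]-2,6-dimethoxyphenyl}-8-methoxy-6-methylnaphthalen-1-yl acetate | C[C@H](NC(=O)OC(C)(C)C)Cc1cc(OC)c(-c2ccc3cc(C)cc(OC)c3c2OC(C)=O)c(OC)c1
F7 | step 7 | 2-{4-[(2S)-2-aminopropyl]-2,6-dimethoxyphenyl}-8-methoxy-6-methylnaphthalen-1-yl acetate hydrochloride | C[C@H](N)Cc1cc(OC)c(-c2ccc3cc(C)cc(OC)c3c2OC(C)=O)c(OC)c1.Cl
F8 | step 9 | 2-[(3S)-6,8-dimethoxy-1,3-dimethyl-1,2,3,4-tetrahydroisoquinolin-7-yl]-8-methoxy-6-methylnaphthalen-1-ol (C1 epimers) | COc1cc2c(c(OC)c1-c1ccc3cc(C)cc(OC)c3c1O)C(C)N[C@@H](C)C2
F9 | step 9 | 2-[(3S)-2-chloro-6,8-dimethoxy-1,3-dimethyl-1,2,3,4-tetrahydroisoquinolin-7-yl]-8-methoxy-6-methylnaphthalen-1-ol (C1 epimers) | COc1cc2c(c(OC)c1-c1ccc3cc(C)cc(OC)c3c1O)C(C)N(Cl)[C@@H](C)C2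
A1 | alternative 1 | {4-[(2S)-2-acetamidopropyl]-2,6-dimethoxyphenyl}boronic acid | CC(=O)N[C@@H](C)Cc1cc(OC)c(B(O)O)c(OC)c1
A2 | alternative 1 | 2-bromo-8-methoxy-1-(methoxymethoxy)-6-methylnaphthalene | COCOc1c(Br)ccc2cc(C)cc(OC)c12
A3 | alternative 1 | N-[(2S)-1-{3,5-dimethoxy-4-[8-methoxy-1-(methoxymethoxy)-6-methylnaphthalen-2-yl]phenyl}propan-2-yl]acetamide | CC(=O)N[C@@H](C)Cc1cc(OC)c(-c2ccc3cc(C)cc(OC)c3c2OCOC)c(OC)c1
A4 | alternative 2 | 8-methoxy-6-methylnaphthalen-1-ol | COc1cc(C)cc2cccc(O)c12
A5 | alternative 2 | (3S)-6,8-dimethoxy-1,3-dimethyl-3,4-dihydroisoquinoline | COc1cc2c(c(OC)c1)C(C)=N[C@@H](C)C2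
A6 | alternative 3 | 2-[(2E)-3-(4-bromo-2,6-dimethoxyphenyl)prop-2-en-1-yl]-N,N-diethyl-6-methoxy-4-methylbenzamide | CCN(CC)C(=O)c1c(C/C=C/c2c(OC)cc(Br)cc2OC)cc(C)cc1OC
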